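**Retrosynthetic overview**
- Last: rings B and A of the quinolizidin-2-one are closed on a macrocyclic chloro enone with NH3 and CH2O (N-alkylation, aza-Michael, Mannich); C9a, C1 and C3 are thermodynamic, relayed from C9.
- Key step: a photochemical conjunctive macro-olefination closes the 18-membered ring; a light-driven radical C–C bond formation to an acyl vinylphosphonate is followed in the same pot by ring-closing Horner–Wadsworth–Emmons olefination (C1=C9a).
- Before that: the 1-oxaquinolizidine is made by condensation of a 1,3-amino alcohol with a 5-chloro aldehyde and N-alkylation; C9′ and C9a′ are thermodynamic, set by C2′/C3′.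
- Fragments, joined by Wittig olefination: C9 from (R)-cyclohex-3-ene-1-carboxylic acid (ozonolysis, lactone differentiation of the arms); C3′ from (S)-Roche ester, C2′ by chelation-controlled Grignard addition; the C9′ piece from ε-caprolactone.
- Ring order: oxazine + piperidine (oxaquinolizidine) → 18-membered macrocycle → piperidine B → piperidinone A.

Locants: quinolizidin-2-one unit C1, C2 (C=O), C3 (Me), C4, N5, C9, C9a; 1-oxaquinolizidine unit O1′, C2′, C3′ (Me), C4′, N5′, C9′, C9a′. Chains: C9–(CH2)6–C2′ and C1–(CH2)5–C9′.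

Assumption: C1, C3, C9a and C9′, C9a′ of the target are the thermodynamically preferred configurations (all-equatorial trans-fused oxaquinolizidine; trans-fused quinolizidinone with 3-Me and the C9 chain equatorial and the C1 chain axial, which avoids the C1/C9 peri interaction). Only C9, C2′ and C3′ then need chiral-pool or kinetic control.

**Route**

Step 1
Reactants: 1 (R)-cyclohex-3-ene-1-carboxylic acid
Product: 3 (R)-3-(3-hydroxypropyl)oxolan-2-one, via diol acid 2 (not isolated)
Conditions: O3, CH2Cl2/MeOH, −78 °C; NaBH4, −78 → 25 °C; aq. HCl (pH 1); TsOH (cat.), CH2Cl2, 25 °C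
Reagents that add atoms: ozone, [O-][O+]=O
Why: Ozonolysis with NaBH4 work-up opens the ring to diol acid 2 and acid-catalysed lactonisation closes the favoured five-membered lactone on the two-carbon arm, which tells the two arms apart while the purchased stereocentre (later C9) is not involved.

Step 2
Reactants: 3 (R)-3-(3-hydroxypropyl)oxolan-2-one
Product: 4 (R)-3-(3-chloropropyl)oxolan-2-one
Conditions: N-chlorosuccinimide, PPh3, CH2Cl2, 0 → 25 °C
Reagents that add atoms: N-chlorosuccinimide, O=C1CCC(=O)N1Cl
Why: Appel-type chlorination (SN2 on the alkoxyphosphonium ion) turns the free three-carbon arm into the electrophile later used to close ring B, with lactone and stereocentre inert.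

Step 3
Reactants: 4 (R)-3-(3-chloropropyl)oxolan-2-one
Product: 5 (R)-5-chloro-2-(2-hydroxyethyl)-N-methoxy-N-methylpentanamide
Conditions: MeNH(OMe)·HCl, iPrMgCl, THF, −20 → 0 °C; H2O
Reagents that add atoms: N,O-dimethylhydroxylamine hydrochloride, CNOC.Cl
Why: Weinreb aminolysis of the lactone by the chloromagnesium amide frees the two-carbon arm as a primary alcohol and stores the future C9a carbon at the aldehyde oxidation level without epimerising the α-centre.

Step 4
Reactants: 5 (R)-5-chloro-2-(2-hydroxyethyl)-N-methoxy-N-methylpentanamide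
Product: 6 (R)-5-chloro-N-methoxy-N-methyl-2-(2-oxoethyl)pentanamide
Conditions: TEMPO (10 mol %), PhI(OAc)2, CH2Cl2, 25 °C
Reagents that add atoms: none
Why: TEMPO/PhI(OAc)2 oxidation takes the primary alcohol to the aldehyde without over-oxidation and tolerates the Weinreb amide and the alkyl chloride.

Step 5
Reactants: 7 methyl (S)-3-hydroxy-2-methylpropanoate (Roche ester)
Product: 8 methyl (S)-3-(benzyloxy)-2-methylpropanoate
Conditions: BnOC(=NH)CCl3, TfOH (cat.), CH2Cl2/cyclohexane, 0 → 25 °C
Reagents that add atoms: benzyl 2,2,2-trichloroacetimidate, N=C(OCc1ccccc1)C(Cl)(Cl)Cl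
Why: Acid-catalysed benzylation by the trichloroacetimidate method avoids base-induced β-elimination or racemisation and installs the chelating ether needed in step 7.

Step 6
Reactants: 8 methyl (S)-3-(benzyloxy)-2-methylpropanoate
Product: 9 (S)-3-(benzyloxy)-2-methylpropanal
Conditions: iBu2AlH, CH2Cl2, −78 °C; aq. KNaC4H4O6
Reagents that add atoms: none
Why: Partial ester reduction at −78 °C stops at the aluminium hemiacetal and gives the configurationally labile α-methyl aldehyde, which is used crude at once.

Step 7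
Reactants: 9 (S)-3-(benzyloxy)-2-methylpropanal; 10 1-bromo-4-chlorobutane
Product: 12 (2S,3R)-1-(benzyloxy)-7-chloro-2-methylheptan-3-ol, via Grignard reagent 11 (not isolated)
Conditions: 10, Mg, Et2O, 25 °C; then 9 + MgBr2·OEt2, CH2Cl2, −78 °C; H2O
Reagents that add atoms: none
Why: Chelation-controlled (Cram chelate) Grignard addition, in which magnesium bridges the aldehyde and benzyloxy oxygens and the nucleophile enters anti to the α-methyl group, so the purchased C3′ centre sets C2′ as the 2,3-anti (R) carbinol.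

Step 8
Reactants: 12 (2S,3R)-1-(benzyloxy)-7-chloro-2-methylheptan-3-ol
Product: 13 [(5R,6S)-7-(benzyloxy)-5-hydroxy-6-methylheptyl]triphenylphosphonium iodide
Conditions: NaI, PPh3, MeCN, 80 °C
Reagents that add atoms: triphenylphosphine, c1ccc(cc1)P(c1ccccc1)c1ccccc1; sodium iodide, [Na+].[I-]
Why: Finkelstein exchange followed by SN2 quaternisation of PPh3 gives the phosphonium salt, the secondary alcohol needing no protection.

Step 9
Reactants: 13 [(5R,6S)-7-(benzyloxy)-5-hydroxy-6-methylheptyl]triphenylphosphonium iodide; 6 (R)-5-chloro-N-methoxy-N-methyl-2-(2-oxoethyl)pentanamide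
Product: 15 (2R)-2-[(2Z,7R,8S)-9-(benzyloxy)-7-hydroxy-8-methylnon-2-en-1-yl]-5-chloro-N-methoxy-N-methylpentanamide, via oxido ylide 14 (not isolated)
Conditions: KN(SiMe3)2 (2.0 equiv), THF, −78 → 0 °C; then 6, −78 → 25 °C; H2O
Reagents that add atoms: none
Why: Wittig olefination with the unstabilised oxido ylide attacks only the aldehyde of 6 (the Weinreb amide is inert at low temperature) and joins the two chiral-pool fragments, the alkene geometry being irrelevant because it is hydrogenated next.

Step 10
Reactants: 15 (2R)-2-[(2Z,7R,8S)-9-(benzyloxy)-7-hydroxy-8-methylnon-2-en-1-yl]-5-chloro-N-methoxy-N-methylpentanamide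
Product: 16 (2S)-5-chloro-2-[(7R,8S)-7,9-dihydroxy-8-methylnonyl]-N-methoxy-N-methylpentanamide
Conditions: H2 (1 atm), Pd/C, EtOH, 25 °C
Reagents that add atoms: none
Why: Heterogeneous hydrogenation saturates the alkene and hydrogenolyses the benzyl ether in one operation while the primary chloride and the Weinreb amide survive (the descriptor at C2 changes only through CIP priorities).

Step 11
Reactants: 16 (2S)-5-chloro-2-[(7R,8S)-7,9-dihydroxy-8-methylnonyl]-N-methoxy-N-methylpentanamide
Product: 17 (2S)-2-[(7R,8S)-9-azido-7-hydroxy-8-methylnonyl]-5-chloro-N-methoxy-N-methylpentanamide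
Conditions: (PhO)2P(O)N3, iPrO2CN=NCO2iPr, PPh3, THF, 0 °C
Reagents that add atoms: diphenylphosphoryl azide, [N-]=[N+]=NP(=O)(Oc1ccccc1)Oc1ccccc1
Why: Mitsunobu azidation is selective for the primary hydroxyl of the 1,3-diol (SN2 at CH2, no stereocentre involved) and brings in the oxaquinolizidine nitrogen in masked form.

Step 12
Reactants: 18 ε-caprolactone; 19 1-chloro-3-iodopropane
Product: 21 3-(3-chloropropyl)oxepan-2-one (racemic), via lithium enolate 20 (not isolated)
Conditions: LiN(iPr)2, THF, −78 °C; then 19, DMPU, −78 → −30 °C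
Reagents that add atoms: none
Why: Lactone enolate alkylation in which the iodide reacts far faster than the chloride; the new centre (future C9′) is deliberately racemic because it is equilibrated in step 14.

Step 13
Reactants: 21 3-(3-chloropropyl)oxepan-2-one
Product: 22 2-(3-chloropropyl)-6-hydroxyhexanal (in equilibrium with its lactol)
Conditions: iBu2AlH (1.05 equiv), CH2Cl2, −78 °C; aq. KNaC4H4O6
Reagents that add atoms: none
Why: Partial reduction of the seven-membered lactone gives the ring-opened hydroxy aldehyde, a 5-chloro-2-alkylpentanal ready for the annulation.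

Step 14
Reactants: 17 (2S)-2-[(7R,8S)-9-azido-7-hydroxy-8-methylnonyl]-5-chloro-N-methoxy-N-methylpentanamide; 22 2-(3-chloropropyl)-6-hydroxyhexanal
Product: 25 (2S)-5-chloro-2-{6-[(2R,3S,9R,9aS)-9-(4-hydroxybutyl)-3-methylperhydropyrido[2,1-b][1,3]oxazin-2-yl]hexyl}-N-methoxy-N-methylpentanamide, via amino alcohol 23 (not isolated), via oxazinane 24 (not isolated)
Conditions: PPh3, THF/H2O, 50 °C; then 22, 4 Å sieves, CH2Cl2, 25 °C; then K2CO3, MeCN, 70 °C; then AcOH/MeOH (1:10), 40 °C
Reagents that add atoms: none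
Why: Staudinger reduction, then condensation of the 1,3-amino alcohol with the 5-chloro aldehyde to the tetrahydro-1,3-oxazine and 6-exo-tet N-alkylation (the oxaquinolizidine annulation known from xestospongin work), in which imine/enamine and N,O-acetal equilibria make C9′ and C9a′ thermodynamic so that the fixed C2′/C3′ centres drive both into the all-equatorial trans-fused bicycle.

Step 15
Reactants: 25 (2S)-5-chloro-2-{6-[(2R,3S,9R,9aS)-9-(4-hydroxybutyl)-3-methylperhydropyrido[2,1-b][1,3]oxazin-2-yl]hexyl}-N-methoxy-N-methylpentanamide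
Product: 26 (2S)-2-{6-[(2R,3S,9R,9aS)-9-(4-bromobutyl)-3-methylperhydropyrido[2,1-b][1,3]oxazin-2-yl]hexyl}-5-chloro-N-methoxy-N-methylpentanamide
Conditions: CBr4, PPh3, CH2Cl2, 0 °C
Reagents that add atoms: carbon tetrabromide, BrC(Br)(Br)Br
Why: Appel bromination of the primary alcohol under neutral conditions gives the radical precursor while the Weinreb amide, the N,O-acetal and the chloride are inert.

Step 16
Reactants: 26 (2S)-2-{6-[(2R,3S,9R,9aS)-9-(4-bromobutyl)-3-methylperhydropyrido[2,1-b][1,3]oxazin-2-yl]hexyl}-5-chloro-N-methoxy-N-methylpentanamide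
Product: 27 (2S)-2-{6-[(2R,3S,9R,9aS)-9-(4-bromobutyl)-3-methylperhydropyrido[2,1-b][1,3]oxazin-2-yl]hexyl}-5-chloropentanal
Conditions: iBu2AlH, THF, −78 °C; aq. KNaC4H4O6
Reagents that add atoms: none
Why: Weinreb amide reduction stops at the aldehyde through the chelated tetrahedral intermediate, leaving both C–halogen bonds and the α-stereocentre (C9) intact; the aldehyde is used at once.

Step 17
Reactants: 28 diethyl (2-oxobutyl)phosphonate
Product: 29 diethyl (3-oxopent-1-en-2-yl)phosphonate
Conditions: (CH2O)n, piperidine (cat.), AcOH (cat.), MeOH, 65 °C; then TsOH (cat.), toluene, 110 °C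
Reagents that add atoms: formaldehyde, C=O
Why: Knoevenagel-type α-methylenation (Mannich condensation with formaldehyde, then elimination) of the β-keto phosphonate gives the doubly activated radical acceptor, used freshly prepared.

Step 18
Reactants: 27 (2S)-2-{6-[(2R,3S,9R,9aS)-9-(4-bromobutyl)-3-methylperhydropyrido[2,1-b][1,3]oxazin-2-yl]hexyl}-5-chloropentanal; 29 diethyl (3-oxopent-1-en-2-yl)phosphonate
Product: 31 macrocyclic E-chloro-enone (18-membered ring; full description in the compound list), via keto phosphonate 30 (not isolated)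
Conditions: 29 (1.2 equiv, added over 4 h), (Me3Si)3SiH (1.3 equiv), [Ir(dF(CF3)ppy)2(dtbbpy)]PF6 (1 mol %), K2CO3, 18-crown-6 (cat.), MeCN (2 mM in 27), 450 nm LEDs, 25 °C; then 45 °C in the dark
Reagents that add atoms: none
Why: Proposed new method: a photochemical conjunctive macro-olefination in which the excited iridium photocatalyst starts a silyl-radical chain, halogen-atom transfer from the primary bromide gives a C-radical that adds to the CH2 terminus of 29 (polarity-matched Giese addition, forming the C–C bond next to the future C1), the α-keto-α-phosphoryl radical is quenched by the silane (or reduced by the photocatalyst) to 30, and its potassium enolate closes the 18-membered ring by intramolecular Horner–Wadsworth–Emmons olefination of the α-branched aldehyde (C1=C9a) without touching C9; the closest known reaction types are the silyl-mediated photoredox Giese addition of alkyl bromides and the radical–polar crossover conjunctive olefination of vinylphosphonium salts, neither shown with an acyl vinylphosphonate or for ring closure.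

Step 19
Reactants: 31 macrocyclic E-chloro-enone
Product: 34 target CNP0236330.1, via amino enone 32 (not isolated), via piperidine 33 (not isolated)
Conditions: NH3 (7 M in MeOH), NaI (cat.), 60 °C, sealed tube; evaporate; then aq. CH2O (1.5 equiv), AcOH/MeOH (1:10), 40 °C; then K2CO3, MeOH, 25 °C
Reagents that add atoms: ammonia, N; formaldehyde, C=O
Why: Ammonia displaces the chloride and the primary amine closes ring B by reversible 6-exo aza-Michael addition, then an intramolecular Mannich reaction with formaldehyde on the ethyl ketone closes ring A; C9a, C1 and C3 are set under thermodynamic control (retro-Michael and enolisation, finished with K2CO3) by the purchased C9 centre, and the acidic stage lets any C9′ epimer re-equilibrate.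

**Compound list**
1 | (R)-cyclohex-3-ene-1-carboxylic acid | OC(=O)[C@H]1CC=CCC1 | starting material
2 | (R)-5-hydroxy-2-(2-hydroxyethyl)pentanoic acid (not isolated) | OC(=O)[C@@H](CCO)CCCO | intermediate
3 | (R)-3-(3-hydroxypropyl)oxolan-2-one | O=C1OCC[C@H]1CCCO | intermediate
4 | (R)-3-(3-chloropropyl)oxolan-2-one | O=C1OCC[C@H]1CCCCl | intermediate
5 | (R)-5-chloro-2-(2-hydroxyethyl)-N-methoxy-N-methylpentanamide | CON(C)C(=O)[C@@H](CCO)CCCCl | intermediate
6 | (R)-5-chloro-N-methoxy-N-methyl-2-(2-oxoethyl)pentanamide | CON(C)C(=O)[C@@H](CC=O)CCCCl | intermediate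
7 | methyl (S)-3-hydroxy-2-methylpropanoate (Roche ester) | COC(=O)[C@@H](C)CO | starting material
8 | methyl (S)-3-(benzyloxy)-2-methylpropanoate | COC(=O)[C@@H](C)COCc1ccccc1 | intermediate
9 | (S)-3-(benzyloxy)-2-methylpropanal | O=C[C@@H](C)COCc1ccccc1 | intermediate
10 | 1-bromo-4-chlorobutane | ClCCCCBr | starting material
11 | 4-chlorobutylmagnesium bromide (not isolated) | ClCCCC[Mg]Br | intermediate
12 | (2S,3R)-1-(benzyloxy)-7-chloro-2-methylheptan-3-ol | ClCCCC[C@@H](O)[C@@H](C)COCc1ccccc1 | intermediate
13 | [(5R,6S)-7-(benzyloxy)-5-hydroxy-6-methylheptyl]triphenylphosphonium iodide | [I-].c1ccccc1[P+](c1ccccc1)(c1ccccc1)CCCC[C@@H](O)[C@@H](C)COCc1ccccc1 | intermediate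
14 | potassium (2S,3R)-1-(benzyloxy)-2-methyl-7-(triphenylphosphoranylidene)heptan-3-olate (oxido ylide, not isolated) | c1ccccc1P(c1ccccc1)(c1ccccc1)=CCCC[C@@H]([O-])[C@@H](C)COCc1ccccc1.[K+] | intermediate
15 | (2R)-2-[(2Z,7R,8S)-9-(benzyloxy)-7-hydroxy-8-methylnon-2-en-1-yl]-5-chloro-N-methoxy-N-methylpentanamide | CON(C)C(=O)[C@H](CCCCl)C/C=C\CCC[C@@H](O)[C@@H](C)COCc1ccccc1 | intermediate
16 | (2S)-5-chloro-2-[(7R,8S)-7,9-dihydroxy-8-methylnonyl]-N-methoxy-N-methylpentanamide | CON(C)C(=O)[C@H](CCCCl)CCCCCC[C@@H](O)[C@@H](C)CO | intermediate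
17 | (2S)-2-[(7R,8S)-9-azido-7-hydroxy-8-methylnonyl]-5-chloro-N-methoxy-N-methylpentanamide | CON(C)C(=O)[C@H](CCCCl)CCCCCC[C@@H](O)[C@@H](C)CN=[N+]=[N-] | intermediate
18 | ε-caprolactone (oxepan-2-one) | O=C1CCCCCO1 | starting material
19 | 1-chloro-3-iodopropane | ClCCCI | starting material
20 | lithium enolate of oxepan-2-one (not isolated) | [Li+].[O-]C1=CCCCCO1 | intermediate
21 | 3-(3-chloropropyl)oxepan-2-one (racemic) | O=C1OCCCCC1CCCCl | intermediate
22 | 2-(3-chloropropyl)-6-hydroxyhexanal (racemic) | O=CC(CCCCl)CCCCO | intermediate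
23 | (2S)-2-[(7R,8S)-9-amino-7-hydroxy-8-methylnonyl]-5-chloro-N-methoxy-N-methylpentanamide (not isolated) | CON(C)C(=O)[C@H](CCCCl)CCCCCC[C@@H](O)[C@@H](C)CN | intermediate
24 | (2S)-5-chloro-2-{6-[(2S,5S,6R)-2-(1-chloro-8-hydroxyoctan-4-yl)-5-methyl-1,3-oxazinan-6-yl]hexyl}-N-methoxy-N-methylpentanamide (side-chain CH epimeric, not isolated) | CON(C)C(=O)[C@H](CCCCl)CCCCCC[C@H]1O[C@@H](C(CCCCl)CCCCO)NC[C@@H]1C | intermediate
25 | (2S)-5-chloro-2-{6-[(2R,3S,9R,9aS)-9-(4-hydroxybutyl)-3-methylperhydropyrido[2,1-b][1,3]oxazin-2-yl]hexyl}-N-methoxy-N-methylpentanamide | CON(C)C(=O)[C@H](CCCCl)CCCCCC[C@H]1O[C@H]2[C@H](CCCCO)CCCN2C[C@@H]1C | intermediate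
26 | (2S)-2-{6-[(2R,3S,9R,9aS)-9-(4-bromobutyl)-3-methylperhydropyrido[2,1-b][1,3]oxazin-2-yl]hexyl}-5-chloro-N-methoxy-N-methylpentanamide | CON(C)C(=O)[C@H](CCCCl)CCCCCC[C@H]1O[C@H]2[C@H](CCCCBr)CCCN2C[C@@H]1C | intermediate
27 | (2S)-2-{6-[(2R,3S,9R,9aS)-9-(4-bromobutyl)-3-methylperhydropyrido[2,1-b][1,3]oxazin-2-yl]hexyl}-5-chloropentanal | O=C[C@H](CCCCl)CCCCCC[C@H]1O[C@H]2[C@H](CCCCBr)CCCN2C[C@@H]1C | intermediate
28 | diethyl (2-oxobutyl)phosphonate | CCC(=O)CP(=O)(OCC)OCC | starting material
29 | diethyl (3-oxopent-1-en-2-yl)phosphonate | CCC(=O)C(=C)P(=O)(OCC)OCC | intermediate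
30 | diethyl [9-{(2R,3S,9R,9aS)-2-[(7S)-10-chloro-7-formyldecyl]-3-methylperhydropyrido[2,1-b][1,3]oxazin-9-yl}-3-oxononan-4-yl]phosphonate (mixed at the P-bearing carbon, not isolated) | O=C[C@H](CCCCl)CCCCCC[C@H]1O[C@H]2[C@H](CCCCCC(C(=O)CC)P(=O)(OCC)OCC)CCCN2C[C@@H]1C | intermediate
31 | macrocyclic E-chloro-enone: the 2′-(CH2)6 and 9′-(CH2)5 arms of the (2′R,3′S,9′R,9a′S)-3′-methyl-1-oxaquinolizidine are bridged by –CH[(CH2)3Cl]–CH=C(COEt)–, the allylic CH (S, future C9) on the (CH2)6 arm and the acyl-bearing alkene carbon (future C1) on the (CH2)5 arm | CCC(=O)/C1=C/[C@H](CCCCl)CCCCCC[C@H]2O[C@H]3[C@H](CCCCC1)CCCN3C[C@@H]2C | intermediate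
32 | macrocyclic amino enone: 31 with (CH2)3NH2 in place of (CH2)3Cl (not isolated) | CCC(=O)/C1=C/[C@H](CCCN)CCCCCC[C@H]2O[C@H]3[C@H](CCCCC1)CCCN3C[C@@H]2C | intermediate
33 | macrocyclic piperidine ketone: (2S,3S)-2,3-trans-disubstituted piperidine (future C9a, C9) whose C2 carries the (R)-CH(COEt) carbon (future C1); oxaquinolizidine unchanged (not isolated) | N1CCC[C@@H]2CCCCCC[C@H]3O[C@H]4[C@H](CCCCC[C@@H](C(=O)CC)[C@H]21)CCCN4C[C@@H]3C | intermediate
34 | target CNP0236330.1: (1R,3R,9S,9aS)-3-methylquinolizidin-2-one and (2′R,3′S,9′R,9a′S)-3′-methyl-1-oxaquinolizidine joined C9–(CH2)6–C2′ and C1–(CH2)5–C9′ | C[C@@H]1CN2CCC[C@@H]3CCCCCC[C@H]4O[C@H]5[C@H](CCCCC[C@@H](C1=O)[C@H]32)CCCN5C[C@@H]4C | target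

**Step count and risks**

Total: 19 steps, counting the preparation of reagent 29. Longest linear sequence: 12 steps (5, 6, 7, 8, 9, 10, 11, 14, 15, 16, 18, 19); the branch from 1 is equally long.

Steps most likely to fail:

Step 18 (the proposed new method). The phosphonate anion of 30 may be captured by unreacted 29 instead of closing the ring, the macro-olefination may be slow, and the α-branched aldehyde may epimerise under base. The fallback separates the two events with known chemistry. It sets out from 27: exchange of bromide for iodide (NaI, acetone, 20 °C, chloride inert) gives the iodo aldehyde F1; a thermal tin-hydride radical-chain Giese addition to 29 (Bu3SnH, AIBN, C6H6, 80 °C, syringe pump) gives isolated keto phosphonate 30; a separate Masamune–Roush olefination (LiCl, iPr2NEt, MeCN, 1 mM) comes back to the route at 31.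

Step 19. Ammonia may over-alkylate or condense with the enone, and the route relies on the assumption that the natural C1/C3/C9a configuration is the thermodynamic one inside the macrocycle. C9 is γ to the enone, so base is kept mild. The fallback changes how nitrogen and ring A are brought in and sets out from 31: NaN3 (DMF, 50 °C) gives the azido enone F2; α-methylenation of the ethyl ketone ((CH2O)n, PhNHMe·CF3CO2H, THF, 65 °C) gives the azido dienone F3; Staudinger reduction (PPh3, THF/H2O) releases the amino dienone F4, which closes rings B and A by double aza-Michael addition (6-exo, then 6-endo) and, after K2CO3/MeOH equilibration, comes back to the route at 34.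

Step 7. Grignard reagents give lower chelation control than cuprates or allylstannanes, so the anti:syn ratio may be modest. The fallback corrects the stereocentre instead of controlling it and sets out from 9: the addition is run without MgBr2·OEt2 in THF, the syn alcohol F5 is separated from 12 and inverted by Mitsunobu esterification (4-O2NC6H4CO2H, iPrO2CN=NCO2iPr, PPh3) to the 4-nitrobenzoate F6, and methanolysis (K2CO3, MeOH) comes back to the route at 12.

**Further compounds**
F1 | step 18 | (2S)-5-chloro-2-{6-[(2R,3S,9R,9aS)-9-(4-iodobutyl)-3-methylperhydropyrido[2,1-b][1,3]oxazin-2-yl]hexyl}pentanal | O=C[C@H](CCCCl)CCCCCC[C@H]1O[C@H]2[C@H](CCCCI)CCCN2C[C@@H]1C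
F2 | step 19 | macrocyclic azido enone (31 with N3 in place of Cl) | CCC(=O)/C1=C/[C@H](CCCN=[N+]=[N-])CCCCCC[C@H]2O[C@H]3[C@H](CCCCC1)CCCN3C[C@@H]2C
F3 | step 19 | macrocyclic azido dienone (F2 with 2-methylprop-2-enoyl in place of propanoyl) | CC(=C)C(=O)/C1=C/[C@H](CCCN=[N+]=[N-])CCCCCC[C@H]2O[C@H]3[C@H](CCCCC1)CCCN3C[C@@H]2C
F4 | step 19 | macrocyclic amino dienone (F3 with NH2 in place of N3) | CC(=C)C(=O)/C1=C/[C@H](CCCN)CCCCCC[C@H]2O[C@H]3[C@H](CCCCC1)CCCN3C[C@@H]2C
F5 | step 7 | (2S,3S)-1-(benzyloxy)-7-chloro-2-methylheptan-3-ol | ClCCCC[C@H](O)[C@@H](C)COCc1ccccc1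
F6 | step 7 | (2S,3R)-1-(benzyloxy)-7-chloro-2-methylheptan-3-yl 4-nitrobenzoate | ClCCCC[C@@H](OC(=O)c1ccc(cc1)[N+](=O)[O-])[C@@H](C)COCc1ccccc1
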